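**Plan**
- Retrosynthesis: cleave the C9 epoxyangelate ester, cut the ring olefin C1=C10 (metathesis), then cut C8–C9 and C2–C3 (two allylborations of a lactone dialdehyde). Reconnect C3 to C8 (reverse glycol cleavage) to a cyclohexene cis-diol, then cut O–C6 and C11–C7 of the lactone, which leaves toluene cis-dihydrodiol acetonide and 2-bromoacrylic acid.
- Enabling feature: the lactone carbinol C6 is allylic to the Z-olefin C4=C5 and vicinal to C7, and C3 and C8 both carry oxygen. The segment C3–C4(Me)=C5–C6–C7–C8 is therefore a masked (1S,2R)-3-methylcyclohexa-3,5-diene-1,2-diol with C3–C8 as a temporary ring bond.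
- Forward order: dioxolane-fused cyclohexadiene, then the cis-fused α-methylene-γ-lactone ring (key step), then opening of the six-membered ring to a dialdehyde, attachment of the two olefinic arms, the ten-membered ring by metathesis, esterification and desilylation.
- Stereochemistry: C6 and C7 from the dihydrodiol (anti-acetonide face, cis by the ring); Z-C4=C5 inherited from the six-membered ring; C9 and C3 from isopinocampheylborane reagents; C8 by chelation-controlled reduction; the epoxide by Sharpless epoxidation; Z-C1=C10 by the ring constraint.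

Key step: step 6

Remark: diene diol 7 (the cis-dihydrodiol from microbial dioxygenation of toluene) is assumed to be purchasable as the single (1S,2R) enantiomer. Germacrane numbering of the target is used for all intermediates: ring carbons C1–C10, lactone carbons C11–C13, methyl C14 on C10, methyl C15 on C4.

**Step 1**
Reactants: 1 angelic acid
Product: 2 (2Z)-2-methylbut-2-en-1-ol
Conditions: LiAlH4, Et2O, 0 °C to rt; aqueous NaOH work-up
Reagents that add atoms: none
Why: Hydride reduction of the carboxylic acid to the primary allylic alcohol should leave the trisubstituted Z-olefin untouched in cold ether.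

**Step 2**
Reactants: 2 (2Z)-2-methylbut-2-en-1-ol
Product: 3 [(2S,3R)-2,3-dimethyloxiran-2-yl]methanol
Conditions: Ti(OiPr)4 (cat.), L-(+)-diisopropyl tartrate (cat.), t-BuOOH, 4 Å molecular sieves, CH2Cl2, −20 °C
Reagents that add atoms: tert-butyl hydroperoxide, CC(C)(C)OO
Why: Sharpless asymmetric epoxidation, in which the L-(+)-tartrate titanium complex delivers oxygen to the face that gives the 2S centre while the Z-olefin geometry fixes C3 as R.

**Step 3**
Reactants: 3 [(2S,3R)-2,3-dimethyloxiran-2-yl]methanol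
Product: 4 (2R,3R)-2,3-dimethyloxirane-2-carboxylic acid
Conditions: RuCl3·xH2O (cat.), NaIO4, CCl4/MeCN/H2O, rt
Reagents that add atoms: water, O
Why: Catalytic RuO4 oxidation of the primary alcohol through the aldehyde hydrate should give the glycidic acid without touching the two epoxide stereocentres.

**Step 4**
Reactants: 5 2-methylprop-2-en-1-ol
Product: 6 3-(methoxymethoxy)-2-methylprop-1-ene
Conditions: MeOCH2Cl, i-Pr2NEt, CH2Cl2, 0 °C to rt
Reagents that add atoms: chloromethyl methyl ether, COCCl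
Why: Standard O-alkylation of the primary alcohol gives the MOM ether needed as the chelating γ-alkoxyallyl precursor.

**Step 5**
Reactants: 7 (1S,2R)-3-methylcyclohexa-3,5-diene-1,2-diol
Product: 8 (3aR,7aS)-2,2,4-trimethyl-3a,7a-dihydro-1,3-benzodioxole
Conditions: 2,2-dimethoxypropane, TsOH (cat.), acetone, 0 °C
Reagents that add atoms: 2,2-dimethoxypropane, COC(C)(C)OC
Why: Acid-catalysed transketalisation of the cis-diol gives the cis-fused dioxolane, which blocks one face of the diene and suppresses aromatisation.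

**Step 6**
Reactants: 8 (3aR,7aS)-2,2,4-trimethyl-3a,7a-dihydro-1,3-benzodioxole; 9 2-bromoprop-2-enoic acid
Product: 10 (3aR,4S,5R,7aR)-4,5-(isopropylidenedioxy)-6-methyl-3-methylidene-3a,4,5,7a-tetrahydro-1-benzofuran-2(3H)-one
Conditions: Pd(OAc)2 (10 mol %), tri(2-furyl)phosphine (20 mol %), Ag2CO3 (1.2 equiv), MeCN, 60 °C
Reagents that add atoms: none
Why: Proposed new method: zerovalent palladium inserts into the C–Br bond of the 2-bromoacrylate, the divalent 1-carboxyvinylpalladium adds syn across the unsubstituted diene terminus C7 (C11–C7 bond) on the face anti to the dioxolane, and the η3-allyl complex over C6–C5–C4 is captured at C6 by the tethered carboxylate (O–C6 bond) with return of zerovalent palladium; the closest known reaction type is the Larock heteroannulation of 1,3-dienes by ortho-iodobenzoic acids and by hydroxy- or carboxy-substituted vinylic halides. The one ring closed is the γ-lactone, formed as a five-membered ring by attack of the carboxylate oxygen on the proximal allyl terminus (5-exo with respect to the allyl unit), the alternative attack at C4 requiring a bridged seven-membered ring. C7 is set by carbopalladation on the convex, anti-acetonide face, and C6 by the tether, which on a cyclohexenyl allyl complex can reach C6 only from the face that carries C11, so the lactone should be cis-fused. The step needs insertion at C7 and not at the methyl-bearing terminus C4 (secured by the C4 methyl group, which would force a quaternary centre), capture faster than β-hydride loss (secured by the intramolecular five-ring closure and the lack of a syn hydrogen on C7), and survival of the C4=C5 olefin, whose Z geometry is fixed by the six-membered ring.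

**Step 7**
Reactants: 10 lactone acetonide
Product: 12 (2Z)-3-[(2R,3R)-3-formyl-4-methylidene-5-oxooxolan-2-yl]-2-methylprop-2-enal, via cis-diol lactone 11 (not isolated)
Conditions: H5IO6 (1.5 equiv), EtOAc, 0 °C to rt; crude product used at once
Reagents that add atoms: none
Why: Periodic acid should hydrolyse the dioxolane and cleave the C3–C8 glycol bond through the cyclic periodate ester (Malaprade cleavage), leaving C6, C7 and the ring-derived Z-olefin untouched.

**Step 8**
Reactants: 12 lactone dialdehyde; 6 3-(methoxymethoxy)-2-methylprop-1-ene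
Product: 14 (2Z)-3-{(2R,3S)-3-[(1S,2S)-1-hydroxy-2-(methoxymethoxy)-3-methylbut-3-en-1-yl]-4-methylidene-5-oxooxolan-2-yl}-2-methylprop-2-enal, via alkoxyallylborane 13 (not isolated)
Conditions: 6, s-BuLi, THF, −78 °C; (+)-Ipc2BOMe [from (−)-α-pinene]; BF3·OEt2; then 12 (1.0 equiv per 1.05 equiv of borane), −78 °C; 8-hydroxyquinoline, MeOH/Et2O, rt
Reagents that add atoms: none
Why: Brown γ-alkoxyallylboration through a chair Zimmerman–Traxler transition state, in which the Z-borane gives the syn (8S,9S) adduct, the isopinocampheyl groups choose the aldehyde face (the same sense as Felkin–Anh addition anti to the oxygenated ring carbon C6), and the saturated C8 aldehyde should react ahead of the hindered conjugated C3 enal.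

**Step 9**
Reactants: 14 hydroxy enal
Product: 15 (4S,5R)-4-[(1S,2S)-1-hydroxy-2-(methoxymethoxy)-3-methylbut-3-en-1-yl]-5-[(1Z,3S)-3-hydroxy-2-methylhexa-1,5-dien-1-yl]-3-methylideneoxolan-2-one
Conditions: B-allyldiisopinocampheylborane [from (+)-α-pinene, 2.2 equiv], Et2O, −78 °C; 8-hydroxyquinoline, MeOH/Et2O, rt
Reagents that add atoms: B-allyldiisopinocampheylborane from (+)-α-pinene, C=CCB([C@@H]1C[C@@H]2C[C@H]([C@H]1C)C2(C)C)[C@@H]1C[C@@H]2C[C@H]([C@H]1C)C2(C)C
Why: Brown allylboration of the enal through a chair transition state, where the reagent from (+)-α-pinene should set the 3S carbinol under reagent control (C3 is remote from C6) and the lactone and its methylene group are not attacked by the allylborane.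

**Step 10**
Reactants: 15 diol
Product: 16 (1Z,3S)-1-{(2R,3S)-3-[(1S,2S)-1-hydroxy-2-(methoxymethoxy)-3-methylbut-3-en-1-yl]-4-methylidene-5-oxooxolan-2-yl}-2-methylhexa-1,5-dien-3-yl acetate
Conditions: Ac2O (1.2 equiv), pyridine, CH2Cl2, −20 to 0 °C
Reagents that add atoms: acetic anhydride, CC(=O)OC(C)=O
Why: Kinetic acetylation should take the less hindered allylic C3 hydroxyl and leave the C8 hydroxyl, which is flanked by the branched carbons C7 and C9.

**Step 11**
Reactants: 16 monoacetate
Product: 18 (1Z,3S)-1-{(2R,3S)-3-[(1R,2S)-1-hydroxy-2-(methoxymethoxy)-3-methylbut-3-en-1-yl]-4-methylidene-5-oxooxolan-2-yl}-2-methylhexa-1,5-dien-3-yl acetate, via C8 ketone 17 (not isolated)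
Conditions: Dess–Martin periodinane, NaHCO3, CH2Cl2, 0 °C; filtration; then Zn(BH4)2, Et2O, −40 °C
Reagents that add atoms: none
Why: Dess–Martin oxidation gives the α-alkoxy ketone, which Zn(BH4)2 should reduce through the five-membered zinc chelate between the C8 carbonyl and the C9 MOM oxygen (Cram chelate model), hydride arriving anti to the isopropenyl group to give the 8,9-anti (8R) alcohol.

**Step 12**
Reactants: 18 8R alcohol
Product: 19 (1Z,3S)-1-{(2R,3R)-3-[(1R,2S)-1-[(tert-butyldimethylsilyl)oxy]-2-(methoxymethoxy)-3-methylbut-3-en-1-yl]-4-methylidene-5-oxooxolan-2-yl}-2-methylhexa-1,5-dien-3-yl acetate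
Conditions: TBSOTf, 2,6-lutidine, CH2Cl2, −78 to −20 °C
Reagents that add atoms: tert-butyldimethylsilyl trifluoromethanesulfonate, CC(C)(C)[Si](C)(C)OS(=O)(=O)C(F)(F)F
Why: Silyl triflate silylation of the hindered secondary C8 hydroxyl blocks acyl migration and translactonisation in the later steps.

**Step 13**
Reactants: 19 silyl ether
Product: 21 (1Z,3S)-1-{(2R,3R)-3-[(1R,2S)-1-[(tert-butyldimethylsilyl)oxy]-2-hydroxy-3-methylbut-3-en-1-yl]-4-methylidene-5-oxooxolan-2-yl}-2-methylhexa-1,5-dien-3-yl acetate, via bromomethyl ether 20 (not isolated)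
Conditions: Me2BBr, CH2Cl2, −78 °C; then aq. NaHCO3/THF
Reagents that add atoms: none
Why: The bromoborane should cleave the MOM acetal selectively at low temperature, the resulting bromomethyl ether being hydrolysed on work-up while silyl ether, esters and olefins stay intact.

**Step 14**
Reactants: 21 diene alcohol
Product: 22 (3aR,4R,5S,6Z,9S,10Z,11aR)-4-[(tert-butyldimethylsilyl)oxy]-5-hydroxy-6,10-dimethyl-3-methylidene-2-oxo-2,3,3a,4,5,8,9,11a-octahydrocyclodeca[b]furan-9-yl acetate
Conditions: second-generation Hoveyda–Grubbs catalyst (10 mol %), 1,4-benzoquinone (20 mol %), toluene (1 mM), 80 °C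
Reagents that add atoms: none
Why: Ring-closing olefin metathesis between the vinyl group and the 1,1-disubstituted olefin (activated by the free allylic hydroxyl) should close the ten-membered ring, with the cis-lactone and the Z-C4=C5 olefin folding the chain and the ring constraint favouring the Z-C1=C10 olefin, while the electron-poor methylene lactone stays out of the catalytic cycle.

**Step 15**
Reactants: 22 macrocyclic alcohol; 4 (2R,3R)-2,3-dimethyloxirane-2-carboxylic acid
Product: 24 (3aR,4R,5S,6Z,9S,10Z,11aR)-9-(acetyloxy)-4-[(tert-butyldimethylsilyl)oxy]-6,10-dimethyl-3-methylidene-2-oxo-2,3,3a,4,5,8,9,11a-octahydrocyclodeca[b]furan-5-yl (2R,3R)-2,3-dimethyloxirane-2-carboxylate, via mixed anhydride 23 (not isolated)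
Conditions: 4, 2,4,6-trichlorobenzoyl chloride, Et3N, toluene, rt; then 22, DMAP, toluene, rt to 40 °C
Reagents that add atoms: none
Why: Yamaguchi esterification, in which DMAP should transfer the glycidic acyl group of the mixed anhydride to the hindered C9 hydroxyl with retention at C9 and without epimerising the epoxide.

**Step 16**
Reactants: 24 silyl-protected ester
Product: 25 target, (3aS,4R,5S,6Z,9S,10Z,11aR)-9-(acetyloxy)-4-hydroxy-6,10-dimethyl-3-methylidene-2-oxo-2,3,3a,4,5,8,9,11a-octahydrocyclodeca[b]furan-5-yl (2R,3R)-2,3-dimethyloxirane-2-carboxylate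
Conditions: HF·pyridine, pyridine, THF, 0 °C to rt
Reagents that add atoms: none
Why: Buffered fluoride desilylation under mildly acidic conditions should free the C8 hydroxyl without acyl migration from O9, translactonisation or epoxide opening.

**Compound list**
1 | angelic acid, (2Z)-2-methylbut-2-enoic acid | C/C=C(/C)C(=O)O | starting material
2 | (2Z)-2-methylbut-2-en-1-ol | C/C=C(/C)CO | intermediate
3 | [(2S,3R)-2,3-dimethyloxiran-2-yl]methanol | OC[C@]1(C)O[C@@H]1C | intermediate
4 | (2R,3R)-2,3-dimethyloxirane-2-carboxylic acid | OC(=O)[C@]1(C)O[C@@H]1C | intermediate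
5 | 2-methylprop-2-en-1-ol | C=C(C)CO | starting material
6 | 3-(methoxymethoxy)-2-methylprop-1-ene | C=C(C)COCOC | intermediate
7 | (1S,2R)-3-methylcyclohexa-3,5-diene-1,2-diol | CC1=CC=C[C@H](O)[C@@H]1O | starting material
8 | (3aR,7aS)-2,2,4-trimethyl-3a,7a-dihydro-1,3-benzodioxole | CC1=CC=C[C@@H]2OC(C)(C)O[C@H]12 | intermediate
9 | 2-bromoprop-2-enoic acid | C=C(Br)C(=O)O | starting material
10 | (3aR,4S,5R,7aR)-4,5-(isopropylidenedioxy)-6-methyl-3-methylidene-3a,4,5,7a-tetrahydro-1-benzofuran-2(3H)-one (cis-fused lactone anti to the dioxolane) | C=C1C(=O)O[C@@H]2C=C(C)[C@H]3OC(C)(C)O[C@H]3[C@H]12 | intermediate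
11 | (3aS,4S,5R,7aR)-4,5-dihydroxy-6-methyl-3-methylidene-3a,4,5,7a-tetrahydro-1-benzofuran-2(3H)-one | C=C1C(=O)O[C@@H]2C=C(C)[C@@H](O)[C@@H](O)[C@H]12 | intermediate (not isolated)
12 | (2Z)-3-[(2R,3R)-3-formyl-4-methylidene-5-oxooxolan-2-yl]-2-methylprop-2-enal | C=C1C(=O)O[C@H](/C=C(/C)C=O)[C@@H]1C=O | intermediate
13 | [(2Z)-3-(methoxymethoxy)-2-methylprop-2-en-1-yl]diisopinocampheylborane, (−)-α-pinene series | COCO/C=C(/C)CB([C@H]1C[C@H]2C[C@@H]([C@@H]1C)C2(C)C)[C@H]1C[C@H]2C[C@@H]([C@@H]1C)C2(C)C | intermediate (not isolated)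
14 | (2Z)-3-{(2R,3S)-3-[(1S,2S)-1-hydroxy-2-(methoxymethoxy)-3-methylbut-3-en-1-yl]-4-methylidene-5-oxooxolan-2-yl}-2-methylprop-2-enal | C=C(C)[C@H](OCOC)[C@@H](O)[C@H]1[C@@H](/C=C(/C)C=O)OC(=O)C1=C | intermediate
15 | (4S,5R)-4-[(1S,2S)-1-hydroxy-2-(methoxymethoxy)-3-methylbut-3-en-1-yl]-5-[(1Z,3S)-3-hydroxy-2-methylhexa-1,5-dien-1-yl]-3-methylideneoxolan-2-one | C=C(C)[C@H](OCOC)[C@@H](O)[C@H]1[C@@H](/C=C(/C)[C@@H](O)CC=C)OC(=O)C1=C | intermediate
16 | (1Z,3S)-1-{(2R,3S)-3-[(1S,2S)-1-hydroxy-2-(methoxymethoxy)-3-methylbut-3-en-1-yl]-4-methylidene-5-oxooxolan-2-yl}-2-methylhexa-1,5-dien-3-yl acetate | C=C(C)[C@H](OCOC)[C@@H](O)[C@H]1[C@@H](/C=C(/C)[C@@H](OC(C)=O)CC=C)OC(=O)C1=C | intermediate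
17 | (1Z,3S)-1-{(2R,3R)-3-[(2S)-2-(methoxymethoxy)-3-methylbut-3-enoyl]-4-methylidene-5-oxooxolan-2-yl}-2-methylhexa-1,5-dien-3-yl acetate | C=C(C)[C@H](OCOC)C(=O)[C@H]1[C@@H](/C=C(/C)[C@@H](OC(C)=O)CC=C)OC(=O)C1=C | intermediate (not isolated)
18 | (1Z,3S)-1-{(2R,3S)-3-[(1R,2S)-1-hydroxy-2-(methoxymethoxy)-3-methylbut-3-en-1-yl]-4-methylidene-5-oxooxolan-2-yl}-2-methylhexa-1,5-dien-3-yl acetate | C=C(C)[C@H](OCOC)[C@H](O)[C@H]1[C@@H](/C=C(/C)[C@@H](OC(C)=O)CC=C)OC(=O)C1=C | intermediate
19 | (1Z,3S)-1-{(2R,3R)-3-[(1R,2S)-1-[(tert-butyldimethylsilyl)oxy]-2-(methoxymethoxy)-3-methylbut-3-en-1-yl]-4-methylidene-5-oxooxolan-2-yl}-2-methylhexa-1,5-dien-3-yl acetate | C=C(C)[C@H](OCOC)[C@H](O[Si](C)(C)C(C)(C)C)[C@H]1[C@@H](/C=C(/C)[C@@H](OC(C)=O)CC=C)OC(=O)C1=C | intermediate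
20 | (1Z,3S)-1-{(2R,3R)-3-[(1R,2S)-2-(bromomethoxy)-1-[(tert-butyldimethylsilyl)oxy]-3-methylbut-3-en-1-yl]-4-methylidene-5-oxooxolan-2-yl}-2-methylhexa-1,5-dien-3-yl acetate | C=C(C)[C@H](OCBr)[C@H](O[Si](C)(C)C(C)(C)C)[C@H]1[C@@H](/C=C(/C)[C@@H](OC(C)=O)CC=C)OC(=O)C1=C | intermediate (not isolated)
21 | (1Z,3S)-1-{(2R,3R)-3-[(1R,2S)-1-[(tert-butyldimethylsilyl)oxy]-2-hydroxy-3-methylbut-3-en-1-yl]-4-methylidene-5-oxooxolan-2-yl}-2-methylhexa-1,5-dien-3-yl acetate | C=C(C)[C@H](O)[C@H](O[Si](C)(C)C(C)(C)C)[C@H]1[C@@H](/C=C(/C)[C@@H](OC(C)=O)CC=C)OC(=O)C1=C | intermediate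
22 | (3aR,4R,5S,6Z,9S,10Z,11aR)-4-[(tert-butyldimethylsilyl)oxy]-5-hydroxy-6,10-dimethyl-3-methylidene-2-oxo-2,3,3a,4,5,8,9,11a-octahydrocyclodeca[b]furan-9-yl acetate | C=C1C(=O)O[C@@H]2/C=C(/C)[C@@H](OC(C)=O)C/C=C(/C)[C@H](O)[C@H](O[Si](C)(C)C(C)(C)C)[C@H]12 | intermediate
23 | 2,4,6-trichlorobenzoic (2R,3R)-2,3-dimethyloxirane-2-carboxylic anhydride | O=C(OC(=O)[C@]1(C)O[C@@H]1C)c1c(Cl)cc(Cl)cc1Cl | intermediate (not isolated)
24 | (3aR,4R,5S,6Z,9S,10Z,11aR)-9-(acetyloxy)-4-[(tert-butyldimethylsilyl)oxy]-6,10-dimethyl-3-methylidene-2-oxo-2,3,3a,4,5,8,9,11a-octahydrocyclodeca[b]furan-5-yl (2R,3R)-2,3-dimethyloxirane-2-carboxylate | C=C1C(=O)O[C@@H]2/C=C(/C)[C@@H](OC(C)=O)C/C=C(/C)[C@H](OC(=O)[C@]3(C)O[C@@H]3C)[C@H](O[Si](C)(C)C(C)(C)C)[C@H]12 | intermediate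
25 | (3aS,4R,5S,6Z,9S,10Z,11aR)-9-(acetyloxy)-4-hydroxy-6,10-dimethyl-3-methylidene-2-oxo-2,3,3a,4,5,8,9,11a-octahydrocyclodeca[b]furan-5-yl (2R,3R)-2,3-dimethyloxirane-2-carboxylate | C=C1C(=O)O[C@@H]2/C=C(/C)[C@@H](OC(C)=O)C/C=C(/C)[C@H](OC(=O)[C@]3(C)O[C@@H]3C)[C@H](O)[C@H]12 | target

Total step count: 16. Longest linear sequence: 12 steps (7 to 25, steps 5–16).

**Steps most likely to fail**

Step 6 (key annulation). The allylpalladium intermediate may lose a β-hydrogen (from the C4 methyl group or from C3) faster than the carboxylate closes the lactone, the bromoacrylate may be consumed by polymerisation or Michael addition, or insertion into the ring diene may be too slow. The fallback replaces the palladium event by a radical–polar crossover of known type and sets out from 8. Oxidation of methyl hydrogen malonate with Mn(OAc)3·2H2O (trivalent manganese) and Cu(OAc)2·H2O (divalent copper) in AcOH/KOAc at 25–40 °C should add the malonyl radical to C7 anti to the dioxolane; oxidation of the allyl radical and closure of the acid onto C6 then give methyl (3aR,4S,5R,7aR)-4,5-(isopropylidenedioxy)-6-methyl-2-oxo-2,3,3a,4,5,7a-hexahydro-1-benzofuran-3-carboxylate F1 as a C11 epimer mixture. Saponification (LiOH, THF/H2O, then pH 4, with relactonisation) gives the corresponding 3-carboxylic acid F2. Decarboxylative Mannich methylenation (aqueous CH2O, Et2NH, then NaOAc/AcOH, 70 °C) returns to the route at 10.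

Step 8 (first allylboration of the dialdehyde). The two formyl groups may not be discriminated well enough, and the β-acyloxy aldehyde may enolise, epimerise at C7 or eliminate the lactone carboxylate before it is consumed. The fallback differentiates the carbonyls by protection instead of by rate and sets out from 12. Noyori acetalisation (1,2-bis(trimethylsilyloxy)ethane, cat. TMSOTf, CH2Cl2, −78 °C) should take only the saturated aldehyde and give (2Z)-3-[(2R,3R)-3-(1,3-dioxolan-2-yl)-4-methylidene-5-oxooxolan-2-yl]-2-methylprop-2-enal F3. Allylboration with the (+)-α-pinene-derived reagent of step 9 gives (4R,5R)-4-(1,3-dioxolan-2-yl)-5-[(1Z,3S)-3-hydroxy-2-methylhexa-1,5-dien-1-yl]-3-methylideneoxolan-2-one F4, and acetylation (Ac2O, pyridine) gives (1Z,3S)-1-[(2R,3R)-3-(1,3-dioxolan-2-yl)-4-methylidene-5-oxooxolan-2-yl]-2-methylhexa-1,5-dien-3-yl acetate F5. Mild hydrolysis (PPTS, wet acetone) frees (1Z,3S)-1-[(2R,3R)-3-formyl-4-methylidene-5-oxooxolan-2-yl]-2-methylhexa-1,5-dien-3-yl acetate F6. Alkoxyallylboration of F6 with 13 under the conditions of step 8 comes back to the route at 16; this path also removes the need for the selective acetylation of step 10.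

Step 14 (ten-membered ring closure). Oligomerisation may outrun cyclisation, the free allylic alcohol may be isomerised by ruthenium hydrides, or the E-olefin may form. The fallback moves ring closure in front of the protecting-group exchange and sets out from 18. That substrate has no silyl ether beside the 1,1-disubstituted olefin, an allylic ether in place of the free allylic alcohol, and a free C8 hydroxyl that can hydrogen-bond to the lactone carbonyl and fold the chain. Metathesis of 18 under the conditions of step 14 should give (3aS,4R,5S,6Z,9S,10Z,11aR)-4-hydroxy-5-(methoxymethoxy)-6,10-dimethyl-3-methylidene-2-oxo-2,3,3a,4,5,8,9,11a-octahydrocyclodeca[b]furan-9-yl acetate F7. Silylation (TBSOTf, 2,6-lutidine) gives (3aR,4R,5S,6Z,9S,10Z,11aR)-4-[(tert-butyldimethylsilyl)oxy]-5-(methoxymethoxy)-6,10-dimethyl-3-methylidene-2-oxo-2,3,3a,4,5,8,9,11a-octahydrocyclodeca[b]furan-9-yl acetate F8, and MOM cleavage with Me2BBr comes back to the route at 22.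

**Further compounds**
F1 | step 6 | methyl (3aR,4S,5R,7aR)-4,5-(isopropylidenedioxy)-6-methyl-2-oxo-2,3,3a,4,5,7a-hexahydro-1-benzofuran-3-carboxylate (C3 epimers) | COC(=O)C1C(=O)O[C@@H]2C=C(C)[C@H]3OC(C)(C)O[C@H]3[C@H]12
F2 | step 6 | (3aR,4S,5R,7aR)-4,5-(isopropylidenedioxy)-6-methyl-2-oxo-2,3,3a,4,5,7a-hexahydro-1-benzofuran-3-carboxylic acid (C3 epimers) | OC(=O)C1C(=O)O[C@@H]2C=C(C)[C@H]3OC(C)(C)O[C@H]3[C@H]12
F3 | step 8 | (2Z)-3-[(2R,3R)-3-(1,3-dioxolan-2-yl)-4-methylidene-5-oxooxolan-2-yl]-2-methylprop-2-enal | C=C1C(=O)O[C@H](/C=C(/C)C=O)[C@@H]1C1OCCO1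
F4 | step 8 | (4R,5R)-4-(1,3-dioxolan-2-yl)-5-[(1Z,3S)-3-hydroxy-2-methylhexa-1,5-dien-1-yl]-3-methylideneoxolan-2-one | C=C1C(=O)O[C@H](/C=C(/C)[C@@H](O)CC=C)[C@@H]1C1OCCO1
F5 | step 8 | (1Z,3S)-1-[(2R,3R)-3-(1,3-dioxolan-2-yl)-4-methylidene-5-oxooxolan-2-yl]-2-methylhexa-1,5-dien-3-yl acetate | C=C1C(=O)O[C@H](/C=C(/C)[C@@H](OC(C)=O)CC=C)[C@@H]1C1OCCO1
F6 | step 8 | (1Z,3S)-1-[(2R,3R)-3-formyl-4-methylidene-5-oxooxolan-2-yl]-2-methylhexa-1,5-dien-3-yl acetate | C=C1C(=O)O[C@H](/C=C(/C)[C@@H](OC(C)=O)CC=C)[C@@H]1C=O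
F7 | step 14 | (3aS,4R,5S,6Z,9S,10Z,11aR)-4-hydroxy-5-(methoxymethoxy)-6,10-dimethyl-3-methylidene-2-oxo-2,3,3a,4,5,8,9,11a-octahydrocyclodeca[b]furan-9-yl acetate | C=C1C(=O)O[C@@H]2/C=C(/C)[C@@H](OC(C)=O)C/C=C(/C)[C@H](OCOC)[C@H](O)[C@H]12
F8 | step 14 | (3aR,4R,5S,6Z,9S,10Z,11aR)-4-[(tert-butyldimethylsilyl)oxy]-5-(methoxymethoxy)-6,10-dimethyl-3-methylidene-2-oxo-2,3,3a,4,5,8,9,11a-octahydrocyclodeca[b]furan-9-yl acetate | C=C1C(=O)O[C@@H]2/C=C(/C)[C@@H](OC(C)=O)C/C=C(/C)[C@H](OCOC)[C@H](O[Si](C)(C)C(C)(C)C)[C@H]12
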